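**Plan**

1. Retrosynthesis: the O8 silyl ether is removed last; the C4=C5 alkene is traced back to a C5 selenide; the lactone O–C6 bond and C5–Se are traced back to a cis C5=C6 alkene in the ten-membered ring. The ring is then cut at C5=C6 (metathesis), the acyl group at O9, the C9–C10 bond (alkenyl iodide plus aldehyde) and the C7–C8 bond (allylation).
2. Forward: a C1–C5/C10/C14 alkenyl iodide is made from (R)-β-citronellene and a C6–C9/C11–C13 aldehyde from tert-butyl acrylate, acrolein and (R)-glyceraldehyde acetonide. They are joined at C9–C10 and acylated, the carbocycle is closed, then the γ-lactone ring, and finally the alkene is moved to C4=C5.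
3. Enabling feature: C6 bears the lactone oxygen and is allylic to C4=C5, and the C12 carboxyl on C7 is γ,δ to a ring C5=C6 bond. Anti addition across C5=C6 therefore closes the five-membered ring O–C12–C11–C7–C6 and leaves on C5 a group that can leave toward the single C4 hydrogen.
4. Stereochemistry: C4 comes from citronellene and later fixes the C4=C5 geometry. C7 and C8 come from the glyceraldehyde centre through a syn, Felkin-selective indium allylation, and C9 from C8 by Felkin addition. C6 and C5 come from the anti addition steered by C7, and the side-chain centre from (R)-2-methylbutanoic acid.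

Key step: step 14

Remark: germacrane numbering is used throughout (ring C1–C10, lactone carbons C11–C13, formyl C14, methyl C15); (R)-glyceraldehyde acetonide is taken as purchased and distilled before use.

**Route**

Step 1
Reactants: 1 (R)-β-citronellene
Product: 3 (4R)-4-methylhex-5-enal, via ozonide 2 (not isolated)
Conditions: O3 (1.0 equiv, metered), CH2Cl2, −78 °C; PPh3, −78 °C to rt
Reagents that add atoms: ozone, [O-][O+]=O
Why: Ozone attacks the electron-rich trisubstituted alkene much faster than the monosubstituted vinyl group, so chemoselective ozonolysis with reductive work-up should cleave only the isopropylidene end and leave the C4 stereocentre untouched.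

Step 2
Reactants: 3 (4R)-4-methylhex-5-enal; 4 (triphenylphosphoranylidene)acetaldehyde
Product: 5 (2E,6R)-6-methylocta-2,7-dienal
Conditions: toluene, 80 °C
Reagents that add atoms: none
Why: Wittig olefination with the stabilised formyl ylide should give the E-enal and add C10 and C14.

Step 3
Reactants: 5 (2E,6R)-6-methylocta-2,7-dienal
Product: 6 (2Z,6R)-2-iodo-6-methylocta-2,7-dienal
Conditions: I2, K2CO3, DMAP (0.2 equiv), THF/H2O (1:1), rt
Reagents that add atoms: iodine, II
Why: Conjugate addition of DMAP, iodination of the enolate and loss of DMAP (α-iodination of an enal) should give the Z-iodoenal with the chain cis to iodine, while the isolated vinyl group does not react.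

Step 4
Reactants: 6 (2Z,6R)-2-iodo-6-methylocta-2,7-dienal
Product: 7 (3R,6Z)-7-iodo-8,8-dimethoxy-3-methylocta-1,6-diene
Conditions: HC(OMe)3, TsOH·H2O (cat.), MeOH, rt; NaHCO3
Reagents that add atoms: trimethyl orthoformate, COC(OC)OC; methanol, CO
Why: Acid-catalysed acetalisation with orthoformate as water scavenger masks C14 so that the alkenyl iodide can later be coupled to another aldehyde.

Step 5
Reactants: 8 tert-butyl acrylate; 9 acrolein
Product: 10 tert-butyl 3-hydroxy-2-methylidenepent-4-enoate (racemic)
Conditions: DABCO (0.3 equiv), MeOH (cat.), neat, rt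
Reagents that add atoms: none
Why: The Morita–Baylis–Hillman reaction joins the acrylate α-carbon (C11) to the acrolein carbonyl carbon (C7); the racemic carbinol centre is erased in step 6.

Step 6
Reactants: 10 tert-butyl 3-hydroxy-2-methylidenepent-4-enoate
Product: 11 tert-butyl (2Z)-2-(bromomethyl)penta-2,4-dienoate
Conditions: NBS, Me2S, CH2Cl2, 0 °C to rt
Reagents that add atoms: N-bromosuccinimide, O=C1CCC(=O)N1Br
Why: Corey–Kim-type activation of the allylic alcohol followed by SN2' attack of bromide at the acrylate methylene should give the conjugated primary allylic bromide as the 2Z isomer, without acid that would cleave the tert-butyl ester.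

Step 7
Reactants: 11 tert-butyl (2Z)-2-(bromomethyl)penta-2,4-dienoate; 12 (4R)-2,2-dimethyl-1,3-dioxolane-4-carbaldehyde
Product: 13 tert-butyl (3R,4S)-4-[(4R)-2,2-dimethyl-1,3-dioxolan-4-yl]-3-ethenyl-4-hydroxy-2-methylidenebutanoate
Conditions: In (powder), THF/H2O (1:1), rt
Reagents that add atoms: none
Why: In this Barbier allylation the 2-(alkoxycarbonyl)allylindium species should add through its γ-carbon in a six-membered cyclic transition state, giving the branched adduct with C7 and C8 syn, while Felkin–Anh attack anti to the dioxolane oxygen sets C8 from the (R)-aldehyde; the tert-butyl ester prevents lactonisation onto O8.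

Step 8
Reactants: 13 allylation adduct
Product: 14 tert-butyl (3R,4S)-4-[(tert-butyldimethylsilyl)oxy]-4-[(4R)-2,2-dimethyl-1,3-dioxolan-4-yl]-3-ethenyl-2-methylidenebutanoate
Conditions: TBSOTf, 2,6-lutidine, CH2Cl2, −78 to −20 °C
Reagents that add atoms: tert-butyldimethylsilyl triflate, CC(C)(C)[Si](C)(C)OS(=O)(=O)C(F)(F)F
Why: Silyl triflate with a hindered pyridine base silylates the hindered secondary O8 at low temperature, where the acetonide and the tert-butyl ester should survive.

Step 9
Reactants: 14 silyl ether acetonide
Product: 16 tert-butyl (3R,4S)-4-[(tert-butyldimethylsilyl)oxy]-3-ethenyl-2-methylidene-5-oxopentanoate, via diol 15 (not isolated)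
Conditions: H5IO6, EtOAc, rt
Reagents that add atoms: none
Why: Periodic acid should hydrolyse the terminal acetonide and cleave the freed 1,2-diol in the same flask (glycol cleavage), giving the C9 aldehyde; the sacrificed glyceraldehyde centre has by then fixed C7 and C8, and the silyl ether and tert-butyl ester are stable.

Step 10
Reactants: 16 C9 aldehyde; 7 alkenyl iodide
Product: 17 tert-butyl (3R,4S,5R,6E,10R)-4-[(tert-butyldimethylsilyl)oxy]-6-(dimethoxymethyl)-3-ethenyl-5-hydroxy-10-methyl-2-methylidenedodeca-6,11-dienoate
Conditions: CrCl2 (4 equiv), NiCl2 (2 mol%), DMSO, rt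
Reagents that add atoms: none
Why: In the Nozaki–Hiyama–Kishi coupling zerovalent nickel inserts into the C–I bond with retention of geometry and hands the alkenyl group to trivalent chromium, which adds to the aldehyde only (not to the acrylate or the acetal); Felkin–Anh attack anti to the C8 silyloxy group should give the 8,9-anti alcohol (9R).

Step 11
Reactants: 17 C9 alcohol; 18 (R)-2-methylbutanoic acid
Product: 19 tert-butyl (3R,4S,5R,6E,10R)-4-[(tert-butyldimethylsilyl)oxy]-6-(dimethoxymethyl)-3-ethenyl-10-methyl-2-methylidene-5-{[(2R)-2-methylbutanoyl]oxy}dodeca-6,11-dienoate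
Conditions: DCC, DMAP (0.3 equiv), CH2Cl2, 0 °C to rt
Reagents that add atoms: none
Why: Steglich esterification acylates the free allylic O9 under nearly neutral conditions, which should preserve the α-stereocentre of the acid and the base-sensitive skipped diene at C7.

Step 12
Reactants: 19 acyclic triene ester
Product: 20 tert-butyl 2-[(1R,2Z,4R,7E,9R,10S)-10-[(tert-butyldimethylsilyl)oxy]-8-(dimethoxymethyl)-4-methyl-9-{[(2R)-2-methylbutanoyl]oxy}cyclodeca-2,7-dien-1-yl]prop-2-enoate
Conditions: second-generation Grubbs catalyst RuCl2(=CHPh)(PCy3)(H2IMes) (10 mol%), 1,4-benzoquinone (20 mol%), CH2Cl2 (1 mM), 40 °C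
Reagents that add atoms: none
Why: Ring-closing metathesis should engage only the two monosubstituted vinyl groups (the acrylate and the trisubstituted C1=C10 alkene are far less reactive) and give the cis C5=C6 alkene, because the product is a cis,cis-cyclodeca-1,6-diene, the least strained ten-membered diene, and the ring-cis C1=C10 bond already folds the chain.

Step 13
Reactants: 20 ten-membered tert-butyl ester acetal
Product: 22 ring-closed acrylic acid with free C14 aldehyde and O8 silyl ether, via silyl ester pyridinium salt 21 (not isolated)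
Conditions: TMSOTf (5 equiv), 2,6-lutidine (8 equiv), CH2Cl2, 0 °C; then H2O, rt
Reagents that add atoms: water, O
Why: Silyl triflate with a pyridine base converts a tert-butyl ester into the silyl ester with loss of isobutene and a dimethyl acetal into a pyridinium N,O-acetal; both hydrolyse on aqueous work-up, while the secondary silyl ether and the O9 ester should stay intact.

Step 14
Reactants: 22 ring-closed acrylic acid
Product: 23 5-phenylselanyl-6,12-olide (trans-fused γ-lactone closed)
Conditions: N-(phenylseleno)phthalimide (1.2 equiv), CSA (10 mol%), CH2Cl2, −20 °C to rt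
Reagents that add atoms: N-(phenylseleno)phthalimide, O=C1c2ccccc2C(=O)N1[Se]c1ccccc1
Why: The selenium electrophile released from the phthalimide reagent by the acid catalyst adds reversibly to the electron-rich cis C5=C6 alkene, and the C12 carboxyl oxygen opens the seleniranium ion at C6 from the face opposite to selenium, so O–C6 and C5–Se form in one anti addition. This is the phenylselenolactonisation of a γ,δ-unsaturated carboxylic acid, a well-established reaction type. The γ-lactone (O, C12, C11, C7, C6) closes in the 5-exo mode, which is preferred over 6-endo attack at C5. C6 is set by the alkene face that selenium takes: the C7 stereocentre controls this through the tethered carboxyl, and because the addition is reversible under acid catalysis the more stable trans-fused lactone (H6 and H7 anti) should accumulate; C5 then follows from anti addition to the cis alkene. The step needs chemoselectivity among three alkenes, which is secured because the acrylic acid and enal double bonds are electron-poor and C1=C10 has no nucleophile within reach; the silyl ether on O8 blocks ether formation at C5 and 8,12-lactonisation.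

Step 15
Reactants: 23 5-phenylselanyl-6,12-olide
Product: 25 O8-silylated target with ring-cis C4=C5, via selenoxide 24 (not isolated)
Conditions: NaIO4 (3 equiv), NaHCO3, THF/H2O (3:1), 0 °C to rt
Reagents that add atoms: none
Why: Periodate oxidises selenium to the selenoxide without touching the aldehyde or the alkenes; syn elimination at room temperature should go away from oxygen-bearing C6 toward the single C4 hydrogen, and the relative configuration of C4 and C5 places C3 and C6 cis in the eclipsed transition state, giving the ring-cis trisubstituted alkene.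

Step 16
Reactants: 25 O8-silylated target
Product: 26 target compound
Conditions: HF·pyridine, THF, 0 °C to rt
Reagents that add atoms: none
Why: Fluoride-mediated desilylation under weakly acidic conditions frees O8 without base, so acyl migration from O9, conjugate addition to the methylene lactone and translactonisation should be avoided.

**Compound list**

1 | (R)-β-citronellene, (3R)-3,7-dimethylocta-1,6-diene | C=C[C@H](C)CCC=C(C)C | starting material
2 | 3,3-dimethyl-5-[(3R)-3-methylpent-4-en-1-yl]-1,2,4-trioxolane (ozonide, formed in the flask) | C=C[C@H](C)CCC1OOC(C)(C)O1 | intermediate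
3 | (4R)-4-methylhex-5-enal | C=C[C@H](C)CCC=O | intermediate
4 | (triphenylphosphoranylidene)acetaldehyde | O=CC=P(c1ccccc1)(c1ccccc1)c1ccccc1 | starting material
5 | (2E,6R)-6-methylocta-2,7-dienal | C=C[C@H](C)CC/C=C/C=O | intermediate
6 | (2Z,6R)-2-iodo-6-methylocta-2,7-dienal | C=C[C@H](C)CC/C=C(\I)C=O | intermediate
7 | (3R,6Z)-7-iodo-8,8-dimethoxy-3-methylocta-1,6-diene | C=C[C@H](C)CC/C=C(\I)C(OC)OC | intermediate
8 | tert-butyl acrylate | C=CC(=O)OC(C)(C)C | starting material
9 | acrolein | C=CC=O | starting material
10 | tert-butyl 3-hydroxy-2-methylidenepent-4-enoate (racemic) | C=CC(O)C(=C)C(=O)OC(C)(C)C | intermediate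
11 | tert-butyl (2Z)-2-(bromomethyl)penta-2,4-dienoate | C=C/C=C(\CBr)C(=O)OC(C)(C)C | intermediate
12 | (4R)-2,2-dimethyl-1,3-dioxolane-4-carbaldehyde, (R)-glyceraldehyde acetonide | O=C[C@H]1COC(C)(C)O1 | starting material
13 | tert-butyl (3R,4S)-4-[(4R)-2,2-dimethyl-1,3-dioxolan-4-yl]-3-ethenyl-4-hydroxy-2-methylidenebutanoate (C7/C8 syn, C8 anti to the dioxolane oxygen) | CC1(C)OC[C@@H](O1)[C@@H](O)[C@H](C=C)C(=C)C(=O)OC(C)(C)C | intermediate
14 | tert-butyl (3R,4S)-4-[(tert-butyldimethylsilyl)oxy]-4-[(4R)-2,2-dimethyl-1,3-dioxolan-4-yl]-3-ethenyl-2-methylidenebutanoate | CC1(C)OC[C@@H](O1)[C@@H](O[Si](C)(C)C(C)(C)C)[C@H](C=C)C(=C)C(=O)OC(C)(C)C | intermediate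
15 | tert-butyl (3R,4S,5R)-4-[(tert-butyldimethylsilyl)oxy]-3-ethenyl-5,6-dihydroxy-2-methylidenehexanoate (diol, formed in the flask) | OC[C@@H](O)[C@@H](O[Si](C)(C)C(C)(C)C)[C@H](C=C)C(=C)C(=O)OC(C)(C)C | intermediate
16 | tert-butyl (3R,4S)-4-[(tert-butyldimethylsilyl)oxy]-3-ethenyl-2-methylidene-5-oxopentanoate | O=C[C@@H](O[Si](C)(C)C(C)(C)C)[C@H](C=C)C(=C)C(=O)OC(C)(C)C | intermediate
17 | tert-butyl (3R,4S,5R,6E,10R)-4-[(tert-butyldimethylsilyl)oxy]-6-(dimethoxymethyl)-3-ethenyl-5-hydroxy-10-methyl-2-methylidenedodeca-6,11-dienoate (C9 alcohol, 8,9-anti) | C=C[C@H](C)CC/C=C(/C(OC)OC)[C@@H](O)[C@@H](O[Si](C)(C)C(C)(C)C)[C@H](C=C)C(=C)C(=O)OC(C)(C)C | intermediate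
18 | (R)-2-methylbutanoic acid | CC[C@@H](C)C(=O)O | starting material
19 | (2R)-2-methylbutanoate of 17 at O9 | C=C[C@H](C)CC/C=C(/C(OC)OC)[C@@H](OC(=O)[C@H](C)CC)[C@@H](O[Si](C)(C)C(C)(C)C)[C@H](C=C)C(=C)C(=O)OC(C)(C)C | intermediate
20 | tert-butyl 2-[(1R,2Z,4R,7E,9R,10S)-10-[(tert-butyldimethylsilyl)oxy]-8-(dimethoxymethyl)-4-methyl-9-{[(2R)-2-methylbutanoyl]oxy}cyclodeca-2,7-dien-1-yl]prop-2-enoate (cis C5=C6, ring-cis C1=C10) | CC(C)(C)OC(=O)C(=C)[C@H]1/C=C\[C@H](C)CC/C=C(/C(OC)OC)[C@@H](OC(=O)[C@H](C)CC)[C@H]1O[Si](C)(C)C(C)(C)C | intermediate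
21 | trimethylsilyl ester of 22 with C14 as methoxy(2,6-dimethylpyridinium-1-yl)methyl triflate (formed in the flask, C14 configuration undefined) | C[Si](C)(C)OC(=O)C(=C)[C@H]1/C=C\[C@H](C)CC/C=C(/C(OC)[n+]2c(C)cccc2C)[C@@H](OC(=O)[C@H](C)CC)[C@H]1O[Si](C)(C)C(C)(C)C.[O-]S(=O)(=O)C(F)(F)F | intermediate
22 | 2-[(1R,2Z,4R,7E,9R,10S)-10-[(tert-butyldimethylsilyl)oxy]-8-formyl-4-methyl-9-{[(2R)-2-methylbutanoyl]oxy}cyclodeca-2,7-dien-1-yl]prop-2-enoic acid (precursor of the key step) | OC(=O)C(=C)[C@H]1/C=C\[C@H](C)CC/C=C(/C=O)[C@@H](OC(=O)[C@H](C)CC)[C@H]1O[Si](C)(C)C(C)(C)C | intermediate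
23 | 8-O-TBS 9-O-[(2R)-2-methylbutanoyl] 14-oxo-5-(phenylselanyl)germacra-1(10),11(13)-dien-12,6-olide; lactone trans-fused, selenium at C5 anti to O6, C4 methyl as in 22 | C=C1C(=O)O[C@@H]2[C@@H]([Se]c3ccccc3)[C@H](C)CC/C=C(/C=O)[C@@H](OC(=O)[C@H](C)CC)[C@@H](O[Si](C)(C)C(C)(C)C)[C@@H]12 | intermediate
24 | selenoxide of 23 (formed in the flask, selenium configuration undefined) | C=C1C(=O)O[C@@H]2[C@@H]([Se](=O)c3ccccc3)[C@H](C)CC/C=C(/C=O)[C@@H](OC(=O)[C@H](C)CC)[C@@H](O[Si](C)(C)C(C)(C)C)[C@@H]12 | intermediate
25 | 8-O-tert-butyldimethylsilyl ether of the target (ring-cis C4=C5 and C1=C10) | C=C1C(=O)O[C@@H]2/C=C(/C)CC/C=C(/C=O)[C@@H](OC(=O)[C@H](C)CC)[C@@H](O[Si](C)(C)C(C)(C)C)[C@@H]12 | intermediate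
26 | (6R,7R,8S,9R)-8-hydroxy-9-[(2R)-2-methylbutanoyloxy]-14-oxogermacra-1(10),4,11(13)-trien-12,6-olide, both ring alkenes ring-cis | C=C1C(=O)O[C@@H]2/C=C(/C)CC/C=C(/C=O)[C@@H](OC(=O)[C@H](C)CC)[C@@H](O)[C@@H]12 | target

**Step count and risks**

Total steps: 16. Longest linear sequence: 12 steps (steps 5 to 16, from tert-butyl acrylate and acrolein); the citronellene branch (steps 1 to 4) joins at step 10.

Most likely to fail:

Step 12 (ring closure). Oligomerisation by intermolecular metathesis, or migration of the C6 vinyl group into conjugation with the acrylate by ruthenium hydride species, may outrun closure of the ten-membered ring. The fallback closes the ring at C9–C10 instead and sets out from 7 and 16. A cis-selective cross-metathesis of the two vinyl groups, run with excess 7 and the cyclometalated ruthenium nitrate catalyst Ru(NO3)(=CH-C6H4-2-OiPr)(C,C-chelating N-adamantyl-N'-mesitylimidazolin-2-ylidene), would give the linear cis-alkene iodo aldehyde F1. An intramolecular Nozaki–Hiyama–Kishi reaction (CrCl2, NiCl2 cat., DMF/THF, high dilution) would then form the C9–C10 bond, again under Felkin control from C8, and give the ten-membered C9 alcohol F2. Esterification with 18 (DCC, DMAP) returns to the route at 20.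

Step 14 (key step). Selenium may take the other alkene face, which would give the cis-fused lactone with C5 and C6 both inverted and later the wrong C4=C5 geometry; 6-endo closure is a lesser concern.

Step 10 (fragment coupling). Facial selectivity at C9 may be low, or the coupling of two hindered partners slow, leaving a mixture of C9 epimers. The fallback sets out from 17 as that mixture and replaces substrate-controlled addition by reagent-controlled reduction. Dess–Martin oxidation would give the C9 enone F3. Reduction with the (R)-2-methyl-CBS-oxazaborolidine and catecholborane in toluene at −78 °C, the trisubstituted alkenyl group acting as the large substituent, should deliver the 9R alcohol and return to the route at 17.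

**Further compounds**

F1 | step 12 | tert-butyl (3R,4Z,6R,9Z)-3-[(1S)-1-[(tert-butyldimethylsilyl)oxy]-2-oxoethyl]-10-iodo-11,11-dimethoxy-6-methyl-2-methylideneundeca-4,9-dienoate | CC(C)(C)OC(=O)C(=C)[C@@H](/C=C\[C@H](C)CC/C=C(\I)C(OC)OC)[C@H](O[Si](C)(C)C(C)(C)C)C=O
F2 | step 12 | tert-butyl 2-[(1R,2Z,4R,7E,9R,10S)-10-[(tert-butyldimethylsilyl)oxy]-8-(dimethoxymethyl)-9-hydroxy-4-methylcyclodeca-2,7-dien-1-yl]prop-2-enoate | CC(C)(C)OC(=O)C(=C)[C@H]1/C=C\[C@H](C)CC/C=C(/C(OC)OC)[C@@H](O)[C@H]1O[Si](C)(C)C(C)(C)C
F3 | step 10 | tert-butyl (3R,4S,6Z,10R)-4-[(tert-butyldimethylsilyl)oxy]-6-(dimethoxymethyl)-3-ethenyl-10-methyl-2-methylidene-5-oxododeca-6,11-dienoate | C=C[C@H](C)CC/C=C(/C(OC)OC)C(=O)[C@@H](O[Si](C)(C)C(C)(C)C)[C@H](C=C)C(=C)C(=O)OC(C)(C)C
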